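**Plan**

1. Enabling feature (labdane numbering): trans-fused rings A and B in which C4 carries a methyl and an axial carboxyl, C10 an angular methyl, and C8 an exocyclic methylene beside the side-chain carbon C9. This is the imprint of a C4 keto-ester radical adding across C5=C10 and then C8=C9 of an E,E-diene.
2. Cuts, in retrosynthetic order: the O15–acyl bond (oleate); C11–C12 (bicyclic C11 sulfone plus a five-carbon E-allylic bromide); C4–C5 and C9–C10 together (both rings, one operation); C1–C2 (acetoacetate dianion plus 8-bromogeranyl acetate).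
3. Forward: the chain is joined first; ring A then ring B close in one oxidative radical cascade that also delivers C8=C17; the C3 ketone is removed; the ester auxiliary is cleaved reductively; the side chain is attached at C11; O15 is oleoylated; C19 is oxidised to the acid last.
4. Stereochemistry: C4, C5, C9 and C10 arise together in the cascade, relative configuration from chair-like folding of the E,E-diene and absolute configuration from an 8-phenylmenthyl ester. The 13E alkene comes from SeO2 oxidation of the E-methyl of a prenyl ether, and the Z alkene is bought with oleic acid.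

Key step: step 5

Numbering: labdane locants are used for the decalin and side chain (C19 = carbon on the beta face of C4, C18 = C4 methyl, C20 = C10 methyl, C17 = methylene carbon on C8, C11 = CH2 on C9). "Normal configuration" means 5α-H, 9α-H, 10β-CH3 and C19 on the β face. "(−)-8-phenylmenthyl" means (1R,2S,5R)-5-methyl-2-(2-phenylpropan-2-yl)cyclohexyl.

Assumption: the (1R,2S,5R)-8-phenylmenthyl ester is taken to expose the face of the C4 radical that leads to the natural (normal-labdane) decalin; the relative configuration does not depend on this.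

**Route**

Step 1
Reactants: 1 geranyl acetate
Product: 2 (2E,6E)-8-hydroxy-3,7-dimethylocta-2,6-dien-1-yl acetate
Conditions: SeO2 (cat.), salicylic acid (cat.), t-BuOOH, CH2Cl2, rt
Reagents that add atoms: tert-butyl hydroperoxide, CC(C)(C)OO (terminal oxygen source); selenium dioxide, O=[Se]=O (oxygen carrier)
Why: Riley-type allylic oxidation with catalytic SeO2 (ene reaction, then 2,3-sigmatropic shift) attacks the E-methyl of the electron-richer terminal alkene, the alkene next to the acetate being deactivated, so the 6E alcohol should form with C2=C3 untouched.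

Step 2
Reactants: 2 (2E,6E)-8-hydroxy-3,7-dimethylocta-2,6-dien-1-yl acetate
Product: 3 (2E,6E)-8-bromo-3,7-dimethylocta-2,6-dien-1-yl acetate
Conditions: CBr4, PPh3, CH2Cl2, 0 °C
Reagents that add atoms: carbon tetrabromide, BrC(Br)(Br)Br
Why: Appel bromination replaces the primary allylic hydroxyl by SN2 displacement of the oxyphosphonium group at 0 °C, which should preserve both E alkenes and the acetate.

Step 3
Reactants: 4 methyl 2-methyl-3-oxobutanoate; 5 (−)-8-phenylmenthol
Product: 6 (−)-8-phenylmenthyl 2-methyl-3-oxobutanoate (C2 epimers)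
Conditions: DMAP (cat.), toluene, reflux, MeOH distilled off
Reagents that add atoms: none
Why: DMAP-catalysed transesterification of a beta-keto ester is driven by removal of methanol and is the usual way to load a hindered secondary alcohol; the alpha carbon stays epimeric, which is harmless because it later becomes a planar radical.

Step 4
Reactants: 6 (−)-8-phenylmenthyl 2-methyl-3-oxobutanoate; 3 (2E,6E)-8-bromo-3,7-dimethylocta-2,6-dien-1-yl acetate
Product: 8 (−)-8-phenylmenthyl (6E,10E)-12-acetoxy-2,6,10-trimethyl-3-oxododeca-6,10-dienoate (C2 epimers), via keto ester dianion 7 (not isolated)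
Conditions: NaH, THF, 0 °C; n-BuLi, 0 °C; then 3, −78 → 0 °C
Reagents that add atoms: none
Why: Weiler dianion alkylation, in which the more basic gamma carbon of 7 attacks the primary allylic bromide by SN2 far faster than the acetate carbonyl at low temperature, forming C1–C2 and leaving both E alkenes intact.

Step 5
Reactants: 8 (−)-8-phenylmenthyl (6E,10E)-12-acetoxy-2,6,10-trimethyl-3-oxododeca-6,10-dienoate
Product: 12 (−)-8-phenylmenthyl 11-acetoxy-3-oxo-12,13,14,15,16-pentanorlabd-8(17)-en-19-oate (normal configuration), via C4 radical 9 (not isolated), via monocyclic C10 radical 10 (not isolated), via bicyclic C8 radical 11 (not isolated)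
Conditions: Mn(OAc)3·2H2O (2.2 equiv), Cu(OAc)2·H2O (1 equiv), degassed AcOH, 20 °C
Reagents that add atoms: none
Why: Enolisation of the keto ester on trivalent manganese and inner-sphere electron transfer give the electrophilic tertiary radical 9 at C4; this attacks C5 of the electron-rich C5=C10 alkene 6-endo (ring A, bond C4–C5), the tertiary C10 radical 10 attacks C9 of the C8=C9 alkene again 6-endo (ring B, bond C9–C10), and Cu(OAc)2 traps the tertiary C8 radical 11 as an alkylcopper species that loses a methyl hydrogen to leave the C8=C17 methylene, the monovalent copper being returned to the divalent state by the second equivalent of Mn(OAc)3. The closest known reaction type is the Mn(OAc)3/Cu(OAc)2 oxidative free-radical polyene cyclisation of unsaturated 2-alkyl-3-oxo esters, including variants steered by a chiral ester group. Both rings close through chair-like transition states: anti addition across the E C5=C10 alkene makes H5 and the C10 methyl trans (C5, C10), the E geometry of C8=C9 puts the acetoxymethyl group equatorial (C9), and the ester takes the axial position on the C10-methyl face with the C4 methyl equatorial (C4, relative). The absolute sense comes from the 8-phenylmenthyl ester, whose phenyl ring lies over one face of the planar C4 radical so that C5 must bond to the open face. The step needs 6-endo rather than 5-exo closure at both alkenes, which their trisubstitution secures because attack at the less substituted carbon gives a tertiary radical each time, and it needs termination toward the exocyclic alkene, which copper-mediated elimination of the least hindered methyl hydrogen favours. Only two alkenes are present, so the cascade must end after ring B with the C11 acetate in place for later use.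

Step 6
Reactants: 12 (−)-8-phenylmenthyl 11-acetoxy-3-oxo-12,13,14,15,16-pentanorlabd-8(17)-en-19-oate
Product: 13 C3 p-toluenesulfonylhydrazone of 12
Conditions: TsNHNH2, EtOH, 70 °C
Reagents that add atoms: p-toluenesulfonyl hydrazide, Cc1ccc(cc1)S(=O)(=O)NN
Why: Hydrazone condensation at the only ketone under neutral conditions should spare the acetate, the hindered ester and the acid-sensitive exocyclic alkene, and no stereocentre is at risk because C4 is quaternary.

Step 7
Reactants: 13 C3 p-toluenesulfonylhydrazone of 12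
Product: 15 (−)-8-phenylmenthyl 11-acetoxy-12,13,14,15,16-pentanorlabd-8(17)-en-19-oate, via N-boryl tosylhydrazine 14 (not isolated)
Conditions: catecholborane, CHCl3, 0 °C → rt; then NaOAc·3H2O, reflux
Reagents that add atoms: none
Why: Kabalka variant of the Caglioti tosylhydrazone reduction, in which catecholborane adds hydride to C=N to give 14 and acetate-induced loss of sulfinate and N2 from the derived diazene leaves the C3 methylene without touching the esters or the 1,1-disubstituted alkene.

Step 8
Reactants: 15 (−)-8-phenylmenthyl 11-acetoxy-12,13,14,15,16-pentanorlabd-8(17)-en-19-oate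
Product: 16 diol 12,13,14,15,16-pentanorlabd-8(17)-ene-11,19-diol (normal configuration)
Conditions: LiAlH4, THF, 0 °C → reflux; Fieser work-up
Reagents that add atoms: none
Why: LiAlH4 reduction cleaves the acetate and, at reflux, the hindered axial ester to the two primary alcohols and releases auxiliary 5 for recovery; C4 is quaternary, so nothing can epimerise.

Step 9
Reactants: 16 diol 12,13,14,15,16-pentanorlabd-8(17)-ene-11,19-diol
Product: 17 hydroxy sulfide 11-(phenylsulfanyl)-12,13,14,15,16-pentanorlabd-8(17)-en-19-ol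
Conditions: PhSSPh, n-Bu3P, pyridine, rt → 50 °C
Reagents that add atoms: diphenyl disulfide, c1ccc(cc1)SSc1ccccc1
Why: Hata thioetherification (phosphine/disulfide redox condensation), in which thiolate displaces the oxyphosphonium group at primary C11 by SN2 while the neopentyl C19 oxyphosphonium cannot be displaced and reverts to the alcohol on work-up, so sulfide formation should be selective for C11.

Step 10
Reactants: 17 hydroxy sulfide 11-(phenylsulfanyl)-12,13,14,15,16-pentanorlabd-8(17)-en-19-ol
Product: 18 hydroxy sulfone 11-(phenylsulfonyl)-12,13,14,15,16-pentanorlabd-8(17)-en-19-ol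
Conditions: (NH4)6Mo7O24·4H2O (cat.), 30% H2O2, EtOH, 0 °C → rt
Reagents that add atoms: hydrogen peroxide, OO
Why: Molybdate-catalysed peroxide oxidation takes the sulfide to the sulfone through a peroxomolybdate that oxidises sulfur much faster than unactivated alkenes, so the methylene group and the alcohol should survive.

Step 11
Reactants: 19 prenol (3-methylbut-2-en-1-ol)
Product: 20 tert-butyl[(3-methylbut-2-en-1-yl)oxy]diphenylsilane
Conditions: TBDPSCl, imidazole, CH2Cl2, rt
Reagents that add atoms: tert-butyl(chloro)diphenylsilane, CC(C)(C)[Si](Cl)(c1ccccc1)c1ccccc1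
Why: Imidazole-mediated silylation of a primary allylic alcohol gives a TBDPS ether robust enough to carry O15 through the organolithium, amalgam and oxidation steps.

Step 12
Reactants: 20 tert-butyl[(3-methylbut-2-en-1-yl)oxy]diphenylsilane
Product: 21 (2E)-4-[(tert-butyldiphenylsilyl)oxy]-2-methylbut-2-en-1-ol
Conditions: SeO2 (cat.), salicylic acid (cat.), t-BuOOH, CH2Cl2, rt
Reagents that add atoms: tert-butyl hydroperoxide, CC(C)(C)OO (terminal oxygen source); selenium dioxide, O=[Se]=O (oxygen carrier)
Why: Riley-type allylic oxidation functionalises the E-methyl of the trisubstituted alkene (ene reaction, then 2,3-sigmatropic shift), which fixes the E geometry of the future C13=C14 alkene.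

Step 13
Reactants: 21 (2E)-4-[(tert-butyldiphenylsilyl)oxy]-2-methylbut-2-en-1-ol
Product: 22 tert-butyl{[(2E)-4-bromo-3-methylbut-2-en-1-yl]oxy}diphenylsilane
Conditions: CBr4, PPh3, CH2Cl2, 0 °C
Reagents that add atoms: carbon tetrabromide, BrC(Br)(Br)Br
Why: Appel bromination of the primary allylic alcohol by SN2 displacement should give the E-allylic bromide without transposition, the silyl ether being inert.

Step 14
Reactants: 18 hydroxy sulfone 11-(phenylsulfonyl)-12,13,14,15,16-pentanorlabd-8(17)-en-19-ol; 22 tert-butyl{[(2E)-4-bromo-3-methylbut-2-en-1-yl]oxy}diphenylsilane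
Product: 24 15-[(tert-butyldiphenylsilyl)oxy]-11-(phenylsulfonyl)labda-8(17),13E-dien-19-ol (C11 epimers), via dilithiated hydroxy sulfone 23 (not isolated)
Conditions: n-BuLi (2.1 equiv), THF–DMPU, −78 °C; then 22, −78 → −20 °C
Reagents that add atoms: none
Why: Sulfone carbanion alkylation (Julia-type coupling), in which the second equivalent of base deprotonates C11 next to the sulfone and the carbanion of 23 attacks the primary allylic bromide by SN2 to form C11–C12 with the E alkene untouched; the new C11 centre forms as a mixture and is erased in the next step.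

Step 15
Reactants: 24 15-[(tert-butyldiphenylsilyl)oxy]-11-(phenylsulfonyl)labda-8(17),13E-dien-19-ol
Product: 25 silyl ether 15-[(tert-butyldiphenylsilyl)oxy]labda-8(17),13E-dien-19-ol
Conditions: Na/Hg (6% Na), Na2HPO4, MeOH–THF, −20 °C
Reagents that add atoms: none
Why: Reductive desulfonylation with buffered sodium amalgam cleaves the C11–S bond by electron transfer and protonation, and because the sulfone is homoallylic rather than allylic the C13=C14 alkene should keep its position and E geometry.

Step 16
Reactants: 25 silyl ether 15-[(tert-butyldiphenylsilyl)oxy]labda-8(17),13E-dien-19-ol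
Product: 26 aldehyde 15-[(tert-butyldiphenylsilyl)oxy]labda-8(17),13E-dien-19-al
Conditions: Dess–Martin periodinane, NaHCO3, CH2Cl2, rt
Reagents that add atoms: none
Why: Dess–Martin oxidation of the only free hydroxyl gives the non-enolisable neopentyl aldehyde under buffered conditions that leave both alkenes and the silyl ether alone.

Step 17
Reactants: 26 aldehyde 15-[(tert-butyldiphenylsilyl)oxy]labda-8(17),13E-dien-19-al
Product: 27 hydroxy aldehyde 15-hydroxylabda-8(17),13E-dien-19-al
Conditions: Bu4NF, THF, 0 °C → rt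
Reagents that add atoms: none
Why: Fluoride-mediated desilylation cleaves the Si–O bond selectively, and the C19 aldehyde has no alpha hydrogen and so cannot enolise or epimerise under the basic conditions.

Step 18
Reactants: 27 hydroxy aldehyde 15-hydroxylabda-8(17),13E-dien-19-al; 28 oleic acid
Product: 30 19-oxolabda-8(17),13E-dien-15-yl (9Z)-octadec-9-enoate, via oleic O-acylisourea 29 (not isolated)
Conditions: EDC·HCl, DMAP (cat.), CH2Cl2, 0 °C → rt
Reagents that add atoms: none
Why: Steglich esterification, in which the carbodiimide activates oleic acid as 29 and DMAP passes the acyl group to the primary allylic alcohol under neutral conditions that keep the Z alkene, the aldehyde and the exocyclic alkene intact.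

Step 19
Reactants: 30 19-oxolabda-8(17),13E-dien-15-yl (9Z)-octadec-9-enoate
Product: 31 15-[(9Z)-octadec-9-enoyloxy]labda-8(17),13E-dien-19-oic acid (target)
Conditions: NaClO2, NaH2PO4, 2-methyl-2-butene, t-BuOH–H2O, 0 °C → rt
Reagents that add atoms: sodium chlorite, [Na+].[O-]Cl=O
Why: Pinnick oxidation converts the hindered aldehyde into the carboxylic acid with chlorous acid while 2-methyl-2-butene scavenges HOCl, so the three alkenes and the allylic ester should be untouched and the free acid is obtained without a deprotection.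

**Compound list**

1 | geranyl acetate | CC(C)=CCC/C(C)=C/COC(C)=O | starting material
2 | (2E,6E)-8-hydroxy-3,7-dimethylocta-2,6-dien-1-yl acetate | OC/C(C)=C/CC/C(C)=C/COC(C)=O | intermediate
3 | (2E,6E)-8-bromo-3,7-dimethylocta-2,6-dien-1-yl acetate | BrC/C(C)=C/CC/C(C)=C/COC(C)=O | intermediate
4 | methyl 2-methyl-3-oxobutanoate | COC(=O)C(C)C(C)=O | starting material
5 | (−)-8-phenylmenthol, (1R,2S,5R)-5-methyl-2-(2-phenylpropan-2-yl)cyclohexan-1-ol | CC(C)(c1ccccc1)[C@@H]1CC[C@@H](C)C[C@H]1O | starting material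
6 | (−)-8-phenylmenthyl 2-methyl-3-oxobutanoate (C2 epimers) | CC(=O)C(C)C(=O)O[C@@H]1C[C@H](C)CC[C@H]1C(C)(C)c1ccccc1 | intermediate
7 | sodium lithium dianion (bis-enolate) of 6 | [Li+].[Na+].C=C([O-])C(C)=C([O-])O[C@@H]1C[C@H](C)CC[C@H]1C(C)(C)c1ccccc1 | intermediate
8 | (−)-8-phenylmenthyl (6E,10E)-12-acetoxy-2,6,10-trimethyl-3-oxododeca-6,10-dienoate (C2 epimers) | CC(C(=O)CC/C(C)=C/CC/C(C)=C/COC(C)=O)C(=O)O[C@@H]1C[C@H](C)CC[C@H]1C(C)(C)c1ccccc1 | intermediate
9 | C4 radical of 8 (radical at the ester alpha carbon) | C[C](C(=O)CC/C(C)=C/CC/C(C)=C/COC(C)=O)C(=O)O[C@@H]1C[C@H](C)CC[C@H]1C(C)(C)c1ccccc1 | intermediate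
10 | monocyclic C10 radical (ring A closed, E-allylic acetate side chain on C5) | CC(=O)OC/C=C(C)/CC[C@@H]1[C](C)CCC(=O)[C@]1(C)C(=O)O[C@@H]2C[C@H](C)CC[C@H]2C(C)(C)c2ccccc2 | intermediate
11 | bicyclic C8 radical (rings A and B closed) | C[C]1CC[C@@H]2[C@](C)(CCC(=O)[C@]2(C)C(=O)O[C@@H]3C[C@H](C)CC[C@H]3C(C)(C)c3ccccc3)[C@H]1COC(C)=O | intermediate
12 | (−)-8-phenylmenthyl 11-acetoxy-3-oxo-12,13,14,15,16-pentanorlabd-8(17)-en-19-oate (normal configuration) | C=C1CC[C@@H]2[C@](C)(CCC(=O)[C@]2(C)C(=O)O[C@@H]3C[C@H](C)CC[C@H]3C(C)(C)c3ccccc3)[C@H]1COC(C)=O | intermediate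
13 | C3 p-toluenesulfonylhydrazone of 12 | C=C1CC[C@@H]2[C@](C)(CCC(=NNS(=O)(=O)c3ccc(C)cc3)[C@]2(C)C(=O)O[C@@H]3C[C@H](C)CC[C@H]3C(C)(C)c3ccccc3)[C@H]1COC(C)=O | intermediate
14 | C3 N-(1,3,2-benzodioxaborol-2-yl)-N′-tosylhydrazine (C3 configuration irrelevant) | C=C1CC[C@@H]2[C@](C)(CCC(N(NS(=O)(=O)c3ccc(C)cc3)B3Oc4ccccc4O3)[C@]2(C)C(=O)O[C@@H]3C[C@H](C)CC[C@H]3C(C)(C)c3ccccc3)[C@H]1COC(C)=O | intermediate
15 | (−)-8-phenylmenthyl 11-acetoxy-12,13,14,15,16-pentanorlabd-8(17)-en-19-oate | C=C1CC[C@@H]2[C@](C)(CCC[C@]2(C)C(=O)O[C@@H]3C[C@H](C)CC[C@H]3C(C)(C)c3ccccc3)[C@H]1COC(C)=O | intermediate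
16 | 12,13,14,15,16-pentanorlabd-8(17)-ene-11,19-diol | C=C1CC[C@@H]2[C@](C)(CCC[C@]2(C)CO)[C@H]1CO | intermediate
17 | 11-(phenylsulfanyl)-12,13,14,15,16-pentanorlabd-8(17)-en-19-ol | C=C1CC[C@@H]2[C@](C)(CCC[C@]2(C)CO)[C@H]1CSc3ccccc3 | intermediate
18 | 11-(phenylsulfonyl)-12,13,14,15,16-pentanorlabd-8(17)-en-19-ol | C=C1CC[C@@H]2[C@](C)(CCC[C@]2(C)CO)[C@H]1CS(=O)(=O)c3ccccc3 | intermediate
19 | prenol (3-methylbut-2-en-1-ol) | CC(C)=CCO | starting material
20 | tert-butyl[(3-methylbut-2-en-1-yl)oxy]diphenylsilane | CC(C)=CCO[Si](c1ccccc1)(c1ccccc1)C(C)(C)C | intermediate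
21 | (2E)-4-[(tert-butyldiphenylsilyl)oxy]-2-methylbut-2-en-1-ol | OC/C(C)=C/CO[Si](c1ccccc1)(c1ccccc1)C(C)(C)C | intermediate
22 | tert-butyl{[(2E)-4-bromo-3-methylbut-2-en-1-yl]oxy}diphenylsilane | BrC/C(C)=C/CO[Si](c1ccccc1)(c1ccccc1)C(C)(C)C | intermediate
23 | dilithio derivative of 18 (C19 alkoxide, C11 carbanion) | [Li+].[Li+].C=C1CC[C@@H]2[C@](C)(CCC[C@]2(C)C[O-])[C@H]1[CH-]S(=O)(=O)c3ccccc3 | intermediate
24 | 15-[(tert-butyldiphenylsilyl)oxy]-11-(phenylsulfonyl)labda-8(17),13E-dien-19-ol (C11 epimers) | C=C1CC[C@@H]2[C@](C)(CCC[C@]2(C)CO)[C@H]1C(C/C(C)=C/CO[Si](c3ccccc3)(c3ccccc3)C(C)(C)C)S(=O)(=O)c3ccccc3 | intermediate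
25 | 15-[(tert-butyldiphenylsilyl)oxy]labda-8(17),13E-dien-19-ol | C=C1CC[C@@H]2[C@](C)(CCC[C@]2(C)CO)[C@H]1CC/C(C)=C/CO[Si](c3ccccc3)(c3ccccc3)C(C)(C)C | intermediate
26 | 15-[(tert-butyldiphenylsilyl)oxy]labda-8(17),13E-dien-19-al | C=C1CC[C@@H]2[C@](C)(CCC[C@]2(C)C=O)[C@H]1CC/C(C)=C/CO[Si](c3ccccc3)(c3ccccc3)C(C)(C)C | intermediate
27 | 15-hydroxylabda-8(17),13E-dien-19-al | C=C1CC[C@@H]2[C@](C)(CCC[C@]2(C)C=O)[C@H]1CC/C(C)=C/CO | intermediate
28 | oleic acid, (9Z)-octadec-9-enoic acid | CCCCCCCC/C=C\CCCCCCCC(=O)O | starting material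
29 | O-oleoyl isourea formed from oleic acid and EDC | CCCCCCCC/C=C\CCCCCCCC(=O)OC(NCC)=NCCCN(C)C | intermediate
30 | 19-oxolabda-8(17),13E-dien-15-yl (9Z)-octadec-9-enoate | C=C1CC[C@@H]2[C@](C)(CCC[C@]2(C)C=O)[C@H]1CC/C(C)=C/COC(=O)CCCCCCC/C=C\CCCCCCCC | intermediate
31 | 15-[(9Z)-octadec-9-enoyloxy]labda-8(17),13E-dien-19-oic acid (CNP0287077.1) | C=C1CC[C@@H]2[C@](C)(CCC[C@]2(C)C(=O)O)[C@H]1CC/C(C)=C/COC(=O)CCCCCCC/C=C\CCCCCCCC | target

**Step count**

Total steps: 19. Longest linear sequence: 15 steps (1, 2, 4–10, 14–19). Step 3 and steps 11–13 are side branches.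

**Steps most likely to fail**

Step 5. The ester auxiliary may discriminate poorly between the two faces of the C4 radical, and part of radical 11 may be oxidised toward endocyclic alkenes, so that the decalin is obtained as a mixture of diastereomers that is hard to separate. The fallback replaces induction by resolution; it sets out from bromide 3 and keto ester 4 and returns at diol 16. Gamma-alkylation of 4 with 3 under the conditions of step 4 would give methyl (6E,10E)-12-acetoxy-2,6,10-trimethyl-3-oxododeca-6,10-dienoate F1. The same Mn(OAc)3/Cu(OAc)2 cyclisation would give racemic methyl 11-acetoxy-3-oxo-12,13,14,15,16-pentanorlabd-8(17)-en-19-oate F2, its relative configuration still fixed by the chair-like fold. TsNHNH2 would give the racemic tosylhydrazone F3, and catecholborane followed by NaOAc the racemic methyl 11-acetoxy-12,13,14,15,16-pentanorlabd-8(17)-en-19-oate F4. LiAlH4 would give the racemic 11,19-diol F5. Acylation of the unhindered C11 hydroxyl with (1S)-camphanic chloride (pyridine, DMAP, CH2Cl2, 0 °C) would give the 11-camphanate of the natural diol F6 together with the 11-camphanate of the antipodal diol F7, to be separated by crystallisation or chromatography. Methanolysis of F6 (K2CO3, MeOH) would return enantiopure 16.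

Step 9. Displacement at the beta-branched C11 carbon may be slow, so that elimination toward the C9(11) diene or thioether formation at C19 competes. The fallback keeps C19 masked at the ester level and activates C11 as a sulfonate; it sets out from acetate 15 and returns at hydroxy sulfide 17. K2CO3 in MeOH would remove only the acetate to give (−)-8-phenylmenthyl 11-hydroxy-12,13,14,15,16-pentanorlabd-8(17)-en-19-oate F8. MsCl and Et3N (CH2Cl2, 0 °C) would give the 11-methanesulfonate F9. PhSNa in DMF (50 °C), a soft and weakly basic nucleophile, would give (−)-8-phenylmenthyl 11-(phenylsulfanyl)-12,13,14,15,16-pentanorlabd-8(17)-en-19-oate F10. LiAlH4 (THF, reflux) would then cleave the auxiliary to give 17.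

Step 6. The C3 carbonyl is flanked by quaternary C4 and its bulky axial ester and may condense too slowly, and forcing the reaction with acid may move the exocyclic alkene into the ring. The fallback is a radical deoxygenation through the alcohol; it sets out from ketone 12 and returns at 15. NaBH4 (MeOH, 0 °C) would deliver hydride from the alpha face to give (−)-8-phenylmenthyl 11-acetoxy-3β-hydroxy-12,13,14,15,16-pentanorlabd-8(17)-en-19-oate F11. 1,1'-Thiocarbonyldiimidazole (DMAP, 1,2-dichloroethane, reflux) would give the 3-O-(imidazol-1-ylthiocarbonyl) derivative F12. Bu3SnH with AIBN (toluene, 90 °C; Barton–McCombie deoxygenation) would give 15.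

**Further compounds**

F1 | step 5 | methyl (6E,10E)-12-acetoxy-2,6,10-trimethyl-3-oxododeca-6,10-dienoate | COC(=O)C(C)C(=O)CC/C(C)=C/CC/C(C)=C/COC(C)=O
F2 | step 5 | racemic methyl 11-acetoxy-3-oxo-12,13,14,15,16-pentanorlabd-8(17)-en-19-oate (both enantiomers written) | C=C1CC[C@@H]2[C@](C)(CCC(=O)[C@]2(C)C(=O)OC)[C@H]1COC(C)=O.C=C1CC[C@H]2[C@@](C)(CCC(=O)[C@@]2(C)C(=O)OC)[C@@H]1COC(C)=O
F3 | step 5 | racemic C3 p-toluenesulfonylhydrazone of F2 (both enantiomers written) | C=C1CC[C@@H]2[C@](C)(CCC(=NNS(=O)(=O)c3ccc(C)cc3)[C@]2(C)C(=O)OC)[C@H]1COC(C)=O.C=C1CC[C@H]2[C@@](C)(CCC(=NNS(=O)(=O)c3ccc(C)cc3)[C@@]2(C)C(=O)OC)[C@@H]1COC(C)=O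
F4 | step 5 | racemic methyl 11-acetoxy-12,13,14,15,16-pentanorlabd-8(17)-en-19-oate (both enantiomers written) | C=C1CC[C@@H]2[C@](C)(CCC[C@]2(C)C(=O)OC)[C@H]1COC(C)=O.C=C1CC[C@H]2[C@@](C)(CCC[C@@]2(C)C(=O)OC)[C@@H]1COC(C)=O
F5 | step 5 | racemic 12,13,14,15,16-pentanorlabd-8(17)-ene-11,19-diol (both enantiomers written) | C=C1CC[C@@H]2[C@](C)(CCC[C@]2(C)CO)[C@H]1CO.C=C1CC[C@H]2[C@@](C)(CCC[C@@]2(C)CO)[C@@H]1CO
F6 | step 5 | 11-O-[(1S)-camphanoyl] derivative of the natural diol 16 | C=C1CC[C@@H]2[C@](C)(CCC[C@]2(C)CO)[C@H]1COC(=O)[C@@]34CC[C@@](C)(C(=O)O3)C4(C)C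
F7 | step 5 | 11-O-[(1S)-camphanoyl] derivative of the antipodal diol | C=C1CC[C@H]2[C@@](C)(CCC[C@@]2(C)CO)[C@@H]1COC(=O)[C@@]34CC[C@@](C)(C(=O)O3)C4(C)C
F8 | step 9 | (−)-8-phenylmenthyl 11-hydroxy-12,13,14,15,16-pentanorlabd-8(17)-en-19-oate | C=C1CC[C@@H]2[C@](C)(CCC[C@]2(C)C(=O)O[C@@H]3C[C@H](C)CC[C@H]3C(C)(C)c3ccccc3)[C@H]1CO
F9 | step 9 | (−)-8-phenylmenthyl 11-(methanesulfonyloxy)-12,13,14,15,16-pentanorlabd-8(17)-en-19-oate | C=C1CC[C@@H]2[C@](C)(CCC[C@]2(C)C(=O)O[C@@H]3C[C@H](C)CC[C@H]3C(C)(C)c3ccccc3)[C@H]1COS(C)(=O)=O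
F10 | step 9 | (−)-8-phenylmenthyl 11-(phenylsulfanyl)-12,13,14,15,16-pentanorlabd-8(17)-en-19-oate | C=C1CC[C@@H]2[C@](C)(CCC[C@]2(C)C(=O)O[C@@H]3C[C@H](C)CC[C@H]3C(C)(C)c3ccccc3)[C@H]1CSc3ccccc3
F11 | step 6 | (−)-8-phenylmenthyl 11-acetoxy-3β-hydroxy-12,13,14,15,16-pentanorlabd-8(17)-en-19-oate | C=C1CC[C@@H]2[C@](C)(CC[C@H](O)[C@]2(C)C(=O)O[C@@H]3C[C@H](C)CC[C@H]3C(C)(C)c3ccccc3)[C@H]1COC(C)=O
F12 | step 6 | 3-O-(imidazol-1-ylthiocarbonyl) derivative of F11 | C=C1CC[C@@H]2[C@](C)(CC[C@H](OC(=S)n3ccnc3)[C@]2(C)C(=O)O[C@@H]3C[C@H](C)CC[C@H]3C(C)(C)c3ccccc3)[C@H]1COC(C)=O
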